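**Retrosynthetic overview**
- Sigmoidin B (**1**) is disconnected at the C5'–prenyl bond. It comes from C–H prenylation of (2S)-eriodictyol (**2**), which already carries the only stereocentre and all three rings.
- The bond is formed electrochemically. Anodic oxidation of the B-ring catechol gives an o-quinone, the only oxidisable unit. Tertiary allylsilane **3** (a prenyl-anion equivalent) then adds at C5' by a 1,6-addition (SE2', through the CH2 terminus) and the ring rearomatises.
- **3** is made from prenyl chloride (**4**) and TMSCl (**5**) via prenylmagnesium chloride, which is silylated at the γ-carbon.
- No rings are built, and no stereocentre is touched after the start.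

Assumptions: (S)-eriodictyol (**2**) is purchased (natural, citrus-derived). Silylation of prenylMgCl gives mainly the tertiary silane **3**, and traces of the primary isomer are removed by distillation.

**Step 1**
Reactants: **4** 1-chloro-3-methylbut-2-ene (prenyl chloride); **5** chlorotrimethylsilane
Product: **3** 3-methyl-3-(trimethylsilyl)but-1-ene (α,α-dimethylallyltrimethylsilane)
Conditions: (i) Mg turnings, THF, 0 °C, then (ii) **5**, −20 °C → rt; distil
Reagents that add atoms: TMSCl (**5**), C[Si](C)(C)Cl (SiMe3 ends up in **3**)
Why: The allylic Grignard reacts with the chlorosilane at its γ-carbon through a six-membered SE2' transition state, which gives the tertiary silane (a Grignard silylation). Its Si–C bond sits β to the CH=CH2 terminus, so later attack by an electrophile at CH2 puts the new bond on the primary carbon and leaves the CH=CMe2 unit, which is the prenyl group.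

**Step 2**
Reactants: **2** (2S)-eriodictyol; **3**
Product: **1** sigmoidin B
Conditions: **3** (3 equiv), nBu4NBF4 (0.1 M), HFIP/MeCN 1:4, undivided cell, graphite anode and graphite cathode, constant current 3 mA (~1.5 F/mol), Ar, 25 °C; recover unreacted **2** and recycle
Reagents that add atoms: **3**, C=CC(C)(C)[Si](C)(C)C (supplies the C5H9 prenyl unit; its SiMe3 leaves as Me3Si–F/OR)
Why: Proposed new method: The catechol oxidises at roughly +0.5 V, well below the A-ring phenols, the prenyl-free alkene and the allylsilane. It gives the o-quinone, which HFIP hydrogen-bonding activates. 1,6-Addition at C5' is the site favoured in o-quinone chemistry (for example 5-S-cysteinyldopa from dopaquinone). The nucleophile attacks through the unsubstituted CH2 terminus of **3**, forming a β-silyl cation. BF4⁻ or MeCN removes the silyl group to give the C5'–CH2–CH=CMe2 unit, and tautomerisation restores the catechol. Cathodic H⁺ reduction to H2 balances the two-electron oxidation. The closest known reactions are anodic catechol–o-quinone Michael additions and Hosomi–Sakurai allylation of quinones, but the combination with a tertiary allylsilane as a prenyl transfer agent on an unprotected flavanone is new. No stereocentre is formed, and the medium is acidic to neutral, so the C2 configuration survives (the C2 epimerisation pathway is base-promoted retro-oxa-Michael ring opening).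

**Checks**
- Structure: 2 is C15H12O6 and the prenyl unit adds C5H8 net, giving C20H20O6, which matches **1**.
- Ring sizes and substituents: the chroman-4-one, the 5,7-dihydroxy A-ring and the 3',4'-dihydroxy-5'-prenyl B-ring all match the target.
- Configuration: the C2 stereocentre comes from **2** and is (S), matching [C@@H] in the target SMILES.
- Functional groups: the ketone, the A-ring phenols and the flavanone C2–O bond survive the electrolysis conditions.

**Compound list**
1 | sigmoidin B, (2S)-5,7,3',4'-tetrahydroxy-5'-prenylflavanone | CC(C)=CCc1cc([C@@H]2CC(=O)c3c(O)cc(O)cc3O2)cc(O)c1O | target
2 | (2S)-eriodictyol | Oc1ccc([C@@H]2CC(=O)c3c(O)cc(O)cc3O2)cc1O | starting material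
3 | 3-methyl-3-(trimethylsilyl)but-1-ene | C=CC(C)(C)[Si](C)(C)C | intermediate (reagent)
4 | 1-chloro-3-methylbut-2-ene (prenyl chloride) | CC(C)=CCCl | starting material
5 | chlorotrimethylsilane | C[Si](C)(C)Cl | starting material

**Totals**
Total steps: 2. Longest linear sequence: 2 (**4** → **3** → **1**). Only two steps exist, so the third risk below is a second failure mode of Step 2.

**Three most likely failures and fallbacks**
1. **Step 2 (the proposed new step).** Risks are regioselectivity (C6'/C2' versus C5'), over-oxidation of the more electron-rich product, and [3+2] dihydrobenzofuran formation.
   Fallback (known chemistry, different approach): build the flavanone from a prenylated B-ring. Claisen–Schmidt condensation of 3,4-bis(MOM-oxy)-5-prenylbenzaldehyde with tris-MOM-phloroacetophenone, acid-mediated cyclisation and deprotection give racemic sigmoidin B. Preparative chiral-phase HPLC then isolates the (S)-enantiomer.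
2. **Step 1.** Contamination with the primary prenylsilane isomer would give reverse-prenyl product.
   Fallback: make the regio-pure tertiary silane (as its PhMe2Si analogue) by Cu-catalysed SN2' silylation of prenyl carbonate with PhMe2Si–Bpin, and use it in Step 2.
3. **Step 2, second failure mode** (quinone dimerisation, or flavone formation or racemisation under the electrolysis).
   Fallback: replace the anode with a chemical oxidant. IBX or Ag2O at −40 °C generates the o-quinone, which is then treated with **3** and a mild Lewis acid in a separate stage.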